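**Plan**
- Retrosynthesis: the allyl ether on O5 of ring B is cut last, then the pyran of chromene A (O1–C2 and C4–C4a), then the bond from C8 of ring A to the benzylic CH(CH3) carbon, then the 1-sulfonylethyl handle at C6 of ring B, then the pyran of chromene B.
- Forward: phloroacetophenone → 4-O-allyl ether → pyran of chromene B → 1-tosylethyl group at C6 → union with 3,5-dimethoxyphenol (ring A) → pyran of chromene A → deallylation.
- Enabling feature: the C7 hydroxyl of ring B is ortho to the benzylic carbon, so ring B can be dearomatised to an ortho-quinone methide (C7=O, exocyclic C6=CH–CH3) that re-aromatises as the bond forms. C8 of ring A is ortho to the pyran oxygen O1, so it is one of the two equivalent ortho carbons of 3,5-dimethoxyphenol and the C8/C6 question does not arise.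
- Stereochemistry: the single stereocentre is set in the union by a chiral bifunctional cinchona squaramide (catalyst control) and is carried through basic, thermal and neutral steps only.
- Helpers: the tosyl group leaves in the union; the allyl ether directs closure of pyran B to the oxygen next to the acetyl group, keeps the quinone methide neutral, distinguishes O5 of ring B from the ring A hydroxyl, and is removed last.

Key step: step 4

Assumption: the sense of induction of cinchona squaramides on this methide cannot be derived from a close analogue. The route is written with the catalyst pseudoenantiomer that delivers the (S)-adduct 13; the first run shows which of the two that is.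

Remark: the descriptor at the benzylic carbon reads S in 13, 15 and 16 and R in 17, 18 and 19 only because ligand priorities change; the spatial arrangement is the same throughout.

Remark: in the aqueous formic acid of step 3 the benzylic alcohol 9 is substituted by ionisation of its protonated form; the neutral ortho-quinone methide 12 is formed as a discrete species only under the basic conditions of step 4.

**Step 1**
Reactants: 1 1-(2,4,6-trihydroxyphenyl)ethan-1-one; 2 3-bromoprop-1-ene (allyl bromide)
Product: 3 1-[2,6-dihydroxy-4-(prop-2-en-1-yloxy)phenyl]ethan-1-one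
Conditions: allyl bromide (1.05 equiv), K2CO3 (1.1 equiv), acetone, rt
Reagents that add atoms: allyl bromide, C=CCBr
Why: Williamson etherification should go to the C4 hydroxyl, the only one not hydrogen-bonded to the acetyl carbonyl and the most acidic, while the two chelated ortho hydroxyls stay free.

**Step 2**
Reactants: 3 1-[2,6-dihydroxy-4-(prop-2-en-1-yloxy)phenyl]ethan-1-one; 4 3-methylbut-2-enal
Product: 6 1-[7-hydroxy-2,2-dimethyl-5-(prop-2-en-1-yloxy)-2H-chromen-8-yl]ethan-1-one, via oxatriene 5 (not isolated)
Conditions: 4 (1.2 equiv), ethylenediammonium diacetate (10 mol %), toluene, reflux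
Reagents that add atoms: 3-methylbut-2-enal, CC(C)=CC=O
Why: Knoevenagel-type condensation at one of the two equivalent free ring carbons and oxa-6π electrocyclisation of oxatriene 5 can only close onto the hydroxyl next to the acetyl group because the other neighbouring oxygen is allylated, and limiting the aldehyde suppresses a second annulation.

**Step 3**
Reactants: 6 1-[7-hydroxy-2,2-dimethyl-5-(prop-2-en-1-yloxy)-2H-chromen-8-yl]ethan-1-one; 7 acetaldehyde; 8 sodium 4-methylbenzenesulfinate
Product: 10 racemic 1-[7-hydroxy-2,2-dimethyl-6-[1-(4-methylbenzenesulfonyl)ethyl]-5-(prop-2-en-1-yloxy)-2H-chromen-8-yl]ethan-1-one, via benzylic alcohol 9 (not isolated)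
Conditions: CH3CHO (3 equiv), 4-MeC6H4SO2Na (2 equiv), HCO2H/H2O, rt
Reagents that add atoms: acetaldehyde, CC=O; sodium 4-methylbenzenesulfinate, Cc1ccc(S(=O)[O-])cc1.[Na+]
Why: three-component sulfonylalkylation of a phenol, in which hydroxyalkylation at C6 (the only aromatic CH, ortho or para to three oxygens) gives 9 and acid-promoted SN1-type exchange of its benzylic hydroxyl for the sulfonyl group, by sulfur attack of the sulfinic acid as the protonated alcohol ionises, gives a stable, storable precursor.

**Step 4**
Reactants: 10 racemic 1-[7-hydroxy-2,2-dimethyl-6-[1-(4-methylbenzenesulfonyl)ethyl]-5-(prop-2-en-1-yloxy)-2H-chromen-8-yl]ethan-1-one; 11 3,5-dimethoxyphenol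
Product: 13 1-[7-hydroxy-6-[(1S)-1-(2-hydroxy-4,6-dimethoxyphenyl)ethyl]-2,2-dimethyl-5-(prop-2-en-1-yloxy)-2H-chromen-8-yl]ethan-1-one, via ortho-quinone methide 12 (not isolated)
Conditions: 11 (2 equiv), quinine- or quinidine-derived 3,5-bis(trifluoromethyl)phenyl squaramide (10 mol %, the pseudoenantiomer that gives (S)-13 being chosen by trial), aq. K2CO3, toluene, 0 °C
Reagents that add atoms: 3,5-dimethoxyphenol, COc1cc(O)cc(OC)c1
Why: K2CO3 deprotonates the C7 hydroxyl of 10 and 1,4-elimination of 4-methylbenzenesulfinate dearomatises ring B to ortho-quinone methide 12 (C7=O, exocyclic C6=CH–CH3); the squaramide NH groups bind the C7 carbonyl while the quinuclidine nitrogen binds the hydroxyl of 11, whose ortho carbon adds to the methide carbon, and tautomerisation re-aromatises both rings. The closest known reaction type is the organocatalytic asymmetric Friedel–Crafts alkylation of naphthols and electron-rich phenols by ortho-quinone methides generated in situ from 2-(1-sulfonylalkyl)phenols. No ring is closed. The new stereocentre is set under catalyst control: the chiral pocket decides which face of the planar methide carbon is attacked, and the methide geometry is fixed by the substrate because the methyl group turns towards the small C7 carbonyl oxygen and away from the C5 allyloxy group. The step needs carbon over oxygen alkylation (the aryl benzyl ether reverts to 12), ortho over para attack (hydrogen-bonded delivery from the hydroxyl; the two ortho carbons of 11 are equivalent, which places the new bond at the future C8 of ring A) and single alkylation (excess 11). The allyl ether on O5 keeps 12 neutral and electrophilic, and the basic medium avoids acid-mediated reversal of the bond formation.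

**Step 5**
Reactants: 13 1-[7-hydroxy-6-[(1S)-1-(2-hydroxy-4,6-dimethoxyphenyl)ethyl]-2,2-dimethyl-5-(prop-2-en-1-yloxy)-2H-chromen-8-yl]ethan-1-one; 14 3-chloro-3-methylbut-1-yne
Product: 15 1-[6-[(1S)-1-[2,4-dimethoxy-6-(2-methylbut-3-yn-2-yloxy)phenyl]ethyl]-7-hydroxy-2,2-dimethyl-5-(prop-2-en-1-yloxy)-2H-chromen-8-yl]ethan-1-one
Conditions: 14 (3 equiv), K2CO3 (2 equiv), KI (10 mol %), CuI (5 mol %), acetone, 55 °C (sealed)
Reagents that add atoms: 3-chloro-3-methylbut-1-yne, C#CC(C)(C)Cl
Why: copper-assisted propargylic etherification (Williamson type) should take the ring A hydroxyl only, since the C7 hydroxyl of ring B is chelated to the acetyl carbonyl and flanked by two substituents; the stereocentre is not touched.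

**Step 6**
Reactants: 15 1-[6-[(1S)-1-[2,4-dimethoxy-6-(2-methylbut-3-yn-2-yloxy)phenyl]ethyl]-7-hydroxy-2,2-dimethyl-5-(prop-2-en-1-yloxy)-2H-chromen-8-yl]ethan-1-one
Product: 18 1-[6-[(1R)-1-(5,7-dimethoxy-2,2-dimethyl-2H-chromen-8-yl)ethyl]-7-hydroxy-2,2-dimethyl-5-(prop-2-en-1-yloxy)-2H-chromen-8-yl]ethan-1-one, via allenylphenol 16 (not isolated), via oxatriene 17 (not isolated)
Conditions: DMF, 130 °C
Reagents that add atoms: none
Why: aromatic propargyl Claisen rearrangement to the only free ortho carbon of ring A, 1,5-hydrogen shift and oxa-6π electrocyclisation close the pyran of chromene A with no regiochemical choice, at a temperature at which the doubly ortho-blocked allyl ether of ring B should not rearrange.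

**Step 7**
Reactants: 18 1-[6-[(1R)-1-(5,7-dimethoxy-2,2-dimethyl-2H-chromen-8-yl)ethyl]-7-hydroxy-2,2-dimethyl-5-(prop-2-en-1-yloxy)-2H-chromen-8-yl]ethan-1-one
Product: 19 1-[6-[(1R)-1-(5,7-dimethoxy-2,2-dimethyl-2H-chromen-8-yl)ethyl]-5,7-dihydroxy-2,2-dimethyl-2H-chromen-8-yl]ethan-1-one
Conditions: Pd(PPh3)4 (5 mol %), morpholine (5 equiv), THF, rt
Reagents that add atoms: none
Why: Tsuji–Trost deallylation, in which zerovalent palladium ionises only the allyl aryl ether (the C2–O bonds of the two chromenes lie in the nodal plane of their alkenes) and morpholine traps the allyl unit, under neutral conditions that should spare the acid-labile benzylic stereocentre.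

**Compound list**
1 | 1-(2,4,6-trihydroxyphenyl)ethan-1-one (phloroacetophenone) | CC(=O)c1c(O)cc(O)cc1O | starting material
2 | 3-bromoprop-1-ene (allyl bromide) | C=CCBr | starting material
3 | 1-[2,6-dihydroxy-4-(prop-2-en-1-yloxy)phenyl]ethan-1-one | CC(=O)c1c(O)cc(OCC=C)cc1O | intermediate
4 | 3-methylbut-2-enal | CC(C)=CC=O | starting material
5 | 2-acetyl-3-hydroxy-6-(3-methylbut-2-en-1-ylidene)-5-(prop-2-en-1-yloxy)cyclohexa-2,4-dien-1-one (oxatriene, alkene geometry not defined) | CC(=O)C1=C(O)C=C(OCC=C)C(=CC=C(C)C)C1=O | intermediate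
6 | 1-[7-hydroxy-2,2-dimethyl-5-(prop-2-en-1-yloxy)-2H-chromen-8-yl]ethan-1-one | CC(=O)c1c(O)cc(OCC=C)c2c1OC(C)(C)C=C2 | intermediate
7 | acetaldehyde | CC=O | starting material
8 | sodium 4-methylbenzenesulfinate | Cc1ccc(S(=O)[O-])cc1.[Na+] | starting material
9 | racemic 1-[7-hydroxy-6-(1-hydroxyethyl)-2,2-dimethyl-5-(prop-2-en-1-yloxy)-2H-chromen-8-yl]ethan-1-one | CC(=O)c1c(O)c(C(C)O)c(OCC=C)c2c1OC(C)(C)C=C2 | intermediate
10 | racemic 1-[7-hydroxy-2,2-dimethyl-6-[1-(4-methylbenzenesulfonyl)ethyl]-5-(prop-2-en-1-yloxy)-2H-chromen-8-yl]ethan-1-one | CC(=O)c1c(O)c(C(C)S(=O)(=O)c2ccc(C)cc2)c(OCC=C)c2c1OC(C)(C)C=C2 | intermediate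
11 | 3,5-dimethoxyphenol | COc1cc(O)cc(OC)c1 | starting material
12 | 8-acetyl-6-ethylidene-2,2-dimethyl-5-(prop-2-en-1-yloxy)-2H-chromen-7(6H)-one (ortho-quinone methide, alkene geometry not defined) | CC(=O)C1=C2OC(C)(C)C=CC2=C(OCC=C)C(=CC)C1=O | intermediate
13 | 1-[7-hydroxy-6-[(1S)-1-(2-hydroxy-4,6-dimethoxyphenyl)ethyl]-2,2-dimethyl-5-(prop-2-en-1-yloxy)-2H-chromen-8-yl]ethan-1-one | COc1cc(OC)c([C@H](C)c2c(O)c(C(C)=O)c3OC(C)(C)C=Cc3c2OCC=C)c(O)c1 | intermediate
14 | 3-chloro-3-methylbut-1-yne | C#CC(C)(C)Cl | starting material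
15 | 1-[6-[(1S)-1-[2,4-dimethoxy-6-(2-methylbut-3-yn-2-yloxy)phenyl]ethyl]-7-hydroxy-2,2-dimethyl-5-(prop-2-en-1-yloxy)-2H-chromen-8-yl]ethan-1-one | COc1cc(OC)c([C@H](C)c2c(O)c(C(C)=O)c3OC(C)(C)C=Cc3c2OCC=C)c(OC(C)(C)C#C)c1 | intermediate
16 | 1-[7-hydroxy-6-[(1S)-1-[2-hydroxy-4,6-dimethoxy-3-(3-methylbuta-1,2-dien-1-yl)phenyl]ethyl]-2,2-dimethyl-5-(prop-2-en-1-yloxy)-2H-chromen-8-yl]ethan-1-one (allenylphenol) | COc1cc(OC)c([C@H](C)c2c(O)c(C(C)=O)c3OC(C)(C)C=Cc3c2OCC=C)c(O)c1C=C=C(C)C | intermediate
17 | 2-[(1R)-1-[8-acetyl-7-hydroxy-2,2-dimethyl-5-(prop-2-en-1-yloxy)-2H-chromen-6-yl]ethyl]-3,5-dimethoxy-6-(3-methylbut-2-en-1-ylidene)cyclohexa-2,4-dien-1-one (oxatriene, alkene geometry not defined) | COC1=CC(OC)=C([C@H](C)c2c(O)c(C(C)=O)c3OC(C)(C)C=Cc3c2OCC=C)C(=O)C1=CC=C(C)C | intermediate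
18 | 1-[6-[(1R)-1-(5,7-dimethoxy-2,2-dimethyl-2H-chromen-8-yl)ethyl]-7-hydroxy-2,2-dimethyl-5-(prop-2-en-1-yloxy)-2H-chromen-8-yl]ethan-1-one | COc1cc(OC)c([C@H](C)c2c(O)c(C(C)=O)c3OC(C)(C)C=Cc3c2OCC=C)c2OC(C)(C)C=Cc12 | intermediate
19 | 1-[6-[(1R)-1-(5,7-dimethoxy-2,2-dimethyl-2H-chromen-8-yl)ethyl]-5,7-dihydroxy-2,2-dimethyl-2H-chromen-8-yl]ethan-1-one | COc1cc(OC)c([C@H](C)c2c(O)c3c(c(C(C)=O)c2O)OC(C)(C)C=C3)c2c1C=CC(C)(C)O2 | target

**Step count and risks**
Total step count: 7. Longest linear sequence: 7 steps (1 to 19); 11 enters in step 4.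

Steps most likely to fail:

1. Step 4. The risks are poor facial selectivity on the doubly ortho-flanked methide, an uncatalysed background addition at the water–toluene interface, and tautomerisation of the methide to the vinylphenol. Fallback: from 10, union with 11 under aqueous K2CO3 in toluene without a chiral catalyst should give racemic 1-[7-hydroxy-6-[1-(2-hydroxy-4,6-dimethoxyphenyl)ethyl]-2,2-dimethyl-5-(prop-2-en-1-yloxy)-2H-chromen-8-yl]ethan-1-one F1. This is resolved by preparative chromatography on a polysaccharide chiral stationary phase. The (S)-enantiomer is 13, where the route is rejoined; the antipode 1-[7-hydroxy-6-[(1R)-1-(2-hydroxy-4,6-dimethoxyphenyl)ethyl]-2,2-dimethyl-5-(prop-2-en-1-yloxy)-2H-chromen-8-yl]ethan-1-one F2 is set aside.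

2. Step 3. The risks are slow hydroxyalkylation of the acetyl-bearing ring, capture of the ionised benzylic alcohol by a second molecule of the chromenol instead of sulfinate, and acid-promoted hydration of the chromene alkene. Fallback: from 6, Vilsmeier–Haack formylation (POCl3, DMF, 0 °C to rt, aqueous NaOAc work-up) at C6 should give 8-acetyl-7-hydroxy-2,2-dimethyl-5-(prop-2-en-1-yloxy)-2H-chromene-6-carbaldehyde F3. Aldehyde-selective methyl transfer with MeTi(OiPr)3 (2.2 equiv, THF, −40 °C) gives benzylic alcohol 9, which is treated without purification with 4-methylbenzenesulfinic acid in CH2Cl2 and comes back to the route at 10.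

3. Step 5. The risks are slow or unselective O-alkylation of the hindered ring A hydroxyl by the tertiary propargylic electrophile and loss of the chloride by elimination. Fallback: from 13, direct condensation with 4 (ethylenediammonium diacetate, toluene, reflux) should take place at the only free ortho carbon of ring A, pass through oxatriene 17 by dehydration and close by oxa-6π electrocyclisation. It comes back to the route at 18 and bypasses 15 and 16. The ring B hydroxyl has no free ortho carbon and cannot take part. No compound outside the list is made (F0).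

**Further compounds**
F1 | step 4 | racemic 1-[7-hydroxy-6-[1-(2-hydroxy-4,6-dimethoxyphenyl)ethyl]-2,2-dimethyl-5-(prop-2-en-1-yloxy)-2H-chromen-8-yl]ethan-1-one | COc1cc(OC)c(C(C)c2c(O)c(C(C)=O)c3OC(C)(C)C=Cc3c2OCC=C)c(O)c1
F2 | step 4 | 1-[7-hydroxy-6-[(1R)-1-(2-hydroxy-4,6-dimethoxyphenyl)ethyl]-2,2-dimethyl-5-(prop-2-en-1-yloxy)-2H-chromen-8-yl]ethan-1-one | COc1cc(OC)c([C@@H](C)c2c(O)c(C(C)=O)c3OC(C)(C)C=Cc3c2OCC=C)c(O)c1
F3 | step 3 | 8-acetyl-7-hydroxy-2,2-dimethyl-5-(prop-2-en-1-yloxy)-2H-chromene-6-carbaldehyde | CC(=O)c1c(O)c(C=O)c(OCC=C)c2c1OC(C)(C)C=C2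
F0 | step 5 | none | none
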